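**Retrosynthetic overview**
- The last ring formed is the pyranone ring of the flavanone half. It is closed by O1–C2 bond formation in an enantioselective 6-endo oxa-Michael addition of a 2'-hydroxychalcone, which sets C2 (S); one global hydrogenolysis then frees all phenols.
- The chalcone comes from a Claisen–Schmidt condensation of 2-hydroxy-4,6-bis(benzyloxy)acetophenone with a biaryl aldehyde.
- The biaryl aldehyde comes from a Suzuki–Miyaura coupling (C6''–C2' bond) of a 6-iodo-tri-O-benzylapigenin with an ortho-formyl catechol-ketal boronic acid.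
- The fragments are apigenin (benzylation, C6 iodination), 3,4-dihydroxybenzaldehyde (Ph2C ketal, directed lithiation–borylation) and 2,4,6-trihydroxyacetophenone.
- Ring order: the flavone rings A, C and B are bought intact as apigenin, then biaryl, then chalcone, then the flavanone ring C last.

Assumption: the target string fixes only C2 (S); the 2'–6'' biaryl axis is undefined there and is left uncontrolled (atropisomers, if stable, are carried as a mixture).

**Route**

Step 1
Reactants: 1 apigenin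
Product: 2 7-(benzyloxy)-2-[4-(benzyloxy)phenyl]-5-hydroxy-4H-chromen-4-one
Conditions: BnBr (2.2 equiv), K2CO3 (2.5 equiv), DMF, rt to 50 °C
Reagents that add atoms: benzyl bromide BrCc1ccccc1
Why: Williamson etherification in which the acidic 7-OH and 4'-OH are alkylated while the 5-OH, hydrogen-bonded to the C4 carbonyl, stays free under mild carbonate conditions.

Step 2
Reactants: 2 7-(benzyloxy)-2-[4-(benzyloxy)phenyl]-5-hydroxy-4H-chromen-4-one
Product: 3 7-(benzyloxy)-2-[4-(benzyloxy)phenyl]-5-hydroxy-6-iodo-4H-chromen-4-one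
Conditions: NIS (1.05 equiv), DMF, rt, dark
Reagents that add atoms: N-iodosuccinimide O=C1CCC(=O)N1I
Why: Electrophilic aromatic iodination of the phloroglucinol-type ring A, where a free 5-OH directs the halogen to C6 (5-O-alkyl flavones go to C8 instead).

Step 3
Reactants: 3 7-(benzyloxy)-2-[4-(benzyloxy)phenyl]-5-hydroxy-6-iodo-4H-chromen-4-one
Product: 4 5,7-bis(benzyloxy)-2-[4-(benzyloxy)phenyl]-6-iodo-4H-chromen-4-one
Conditions: BnBr (1.5 equiv), K2CO3 (3 equiv), nBu4NI (cat.), DMF, 70 °C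
Reagents that add atoms: benzyl bromide BrCc1ccccc1
Why: Williamson etherification under forcing conditions caps the chelated 5-OH, which would otherwise form a lactol with the neighbouring formyl group after coupling and compete as a 6-exo oxa-Michael donor at the chalcone stage.

Step 4
Reactants: 5 3,4-dihydroxybenzaldehyde
Product: 6 2,2-diphenyl-1,3-benzodioxole-5-carbaldehyde
Conditions: Ph2CCl2 (1.3 equiv), Ph2O, 175 °C, N2 sweep
Reagents that add atoms: dichlorodiphenylmethane ClC(Cl)(c1ccccc1)c1ccccc1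
Why: Thermal catechol ketalization with loss of HCl gives a diphenylmethylene ketal that has no benzylic C–H (stable to n-BuLi), is a tied-back small ortho group for the hindered coupling, and is hydrogenolysed at the end together with the benzyl ethers.

Step 5
Reactants: 6 2,2-diphenyl-1,3-benzodioxole-5-carbaldehyde
Product: 10 (5-formyl-2,2-diphenyl-1,3-benzodioxol-4-yl)boronic acid, via lithium α-amino alkoxide 7 (not isolated), via ortho-lithiated α-amino alkoxide 8 (not isolated), via lithium aryl(triisopropoxy)borate 9 (not isolated)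
Conditions: LiN(Me)CH2CH2NMe2 (1.1 equiv, from the amine and n-BuLi), THF, −20 °C; n-BuLi (3 equiv), −20 °C, 18 h; B(OiPr)3 (6 equiv), −78 °C to rt; aq. HCl to pH 3, 0 °C
Reagents that add atoms: triisopropyl borate CC(C)OB(OC(C)C)OC(C)C; water O
Why: α-Amino alkoxide-directed ortho-lithiation (Comins protocol), in which the in situ hemiaminal masks the aldehyde and cooperates with the dioxole oxygen to direct n-BuLi to the doubly flanked C4; borate trapping and hydrolysis then return the aldehyde and B(OH)2.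

Step 6
Reactants: 4 5,7-bis(benzyloxy)-2-[4-(benzyloxy)phenyl]-6-iodo-4H-chromen-4-one; 10 (5-formyl-2,2-diphenyl-1,3-benzodioxol-4-yl)boronic acid (2 equiv)
Product: 11 4-{5,7-bis(benzyloxy)-2-[4-(benzyloxy)phenyl]-4-oxo-4H-chromen-6-yl}-2,2-diphenyl-1,3-benzodioxole-5-carbaldehyde
Conditions: Pd(OAc)2 (5 mol %), SPhos (10 mol %), K3PO4 (3 equiv), degassed toluene/H2O (10:1), 100 °C
Reagents that add atoms: none
Why: Suzuki–Miyaura coupling with a dialkylbiarylphosphine ligand suited to tetra-ortho-substituted biaryls (three of the four ortho groups are oxygen, one tied back), with excess boronic acid to offset protodeboronation; the axis forms without control.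

Step 7
Reactants: 12 2,4,6-trihydroxyacetophenone
Product: 13 1-[2,4-bis(benzyloxy)-6-hydroxyphenyl]ethan-1-one
Conditions: BnBr (2.05 equiv), K2CO3 (2.2 equiv), DMF, rt
Reagents that add atoms: benzyl bromide BrCc1ccccc1
Why: Williamson etherification that stops at the dibenzyl ether because the last ortho OH is locked in a hydrogen bond to the acetyl carbonyl.

Step 8
Reactants: 11 4-{5,7-bis(benzyloxy)-2-[4-(benzyloxy)phenyl]-4-oxo-4H-chromen-6-yl}-2,2-diphenyl-1,3-benzodioxole-5-carbaldehyde; 13 1-[2,4-bis(benzyloxy)-6-hydroxyphenyl]ethan-1-one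
Product: 14 (2E)-1-[2,4-bis(benzyloxy)-6-hydroxyphenyl]-3-(4-{5,7-bis(benzyloxy)-2-[4-(benzyloxy)phenyl]-4-oxo-4H-chromen-6-yl}-2,2-diphenyl-1,3-benzodioxol-5-yl)prop-2-en-1-one
Conditions: KOH (50% aq., 20 equiv), EtOH/THF (1:1), rt, 36 h; then 1 M HCl, 0 °C; chromatography to remove any cyclized (racemic) material
Reagents that add atoms: none
Why: Claisen–Schmidt condensation of a methyl ketone with a non-enolizable aldehyde gives the (E)-enone by E1cB dehydration, and the delocalized 2'-phenoxide keeps the chalcone open under strong base.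

Step 9
Reactants: 14 (2E)-1-[2,4-bis(benzyloxy)-6-hydroxyphenyl]-3-(4-{5,7-bis(benzyloxy)-2-[4-(benzyloxy)phenyl]-4-oxo-4H-chromen-6-yl}-2,2-diphenyl-1,3-benzodioxol-5-yl)prop-2-en-1-one
Product: 15 (2S)-5,7-bis(benzyloxy)-2-(4-{5,7-bis(benzyloxy)-2-[4-(benzyloxy)phenyl]-4-oxo-4H-chromen-6-yl}-2,2-diphenyl-1,3-benzodioxol-5-yl)-2,3-dihydro-4H-chromen-4-one
Conditions: quinidine- or quinine-derived squaramide [9-amino(9-deoxy)epi-cinchona N-3,5-bis(trifluoromethyl)phenyl squaramide] (10 mol %, pseudo-enantiomer giving the (2S) product), toluene, 4 Å MS, 0 °C to rt, 48–72 h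
Reagents that add atoms: none
Why: Proposed new method: enantioselective 6-endo-trig oxa-Michael cyclization of a non-activated 2'-hydroxy-6'-alkoxychalcone whose β-aryl group is a di-ortho-substituted biaryl, under bifunctional Brønsted base/hydrogen-bond-donor catalysis; the quinuclidine nitrogen acts as general base on the chelated 2'-OH while the squaramide NH pair binds the enone carbonyl, breaking the internal O–H···O=C bond and holding the enone so that the phenolic oxygen adds to the Si face of C-β (the face that gives 2S), after which the enol tautomerizes to ketone 15; the step forms the O1–C2 bond, closes the pyranone ring and sets the only stereocenter; because 15 has no free 5-OH and its C3–H is too weakly acidic for the amine, retro-oxa-Michael racemization is shut down, and the 6'-benzyloxy group twists the chalcone so ring closure is downhill; closest known reaction type: cinchona thiourea- or squaramide-catalysed asymmetric intramolecular oxa-Michael addition of simple or α-ester-activated 2'-hydroxychalcones to flavanones.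

Step 10
Reactants: 15 (2S)-5,7-bis(benzyloxy)-2-(4-{5,7-bis(benzyloxy)-2-[4-(benzyloxy)phenyl]-4-oxo-4H-chromen-6-yl}-2,2-diphenyl-1,3-benzodioxol-5-yl)-2,3-dihydro-4H-chromen-4-one
Product: 16 (2S)-2-{2-[5,7-dihydroxy-2-(4-hydroxyphenyl)-4-oxo-4H-chromen-6-yl]-3,4-dihydroxyphenyl}-5,7-dihydroxy-2,3-dihydro-4H-chromen-4-one (CNP0285181.1)
Conditions: H2 (1 atm), 10% Pd/C, THF/MeOH (1:1), rt; filtration, Sephadex LH-20
Reagents that add atoms: none
Why: Neutral hydrogenolysis cleaves the five benzyl ethers and the diphenylmethylene ketal in one operation, and with no acid or base present the flavanone ring cannot open, so C2 (S) is retained while the flavone C2=C3 bond and both ketones survive at 1 atm and rt.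

**Compound list**

1 | apigenin (5,7-dihydroxy-2-(4-hydroxyphenyl)-4H-chromen-4-one) | O=c1cc(-c2ccc(O)cc2)oc2cc(O)cc(O)c12 | starting material
2 | 7-(benzyloxy)-2-[4-(benzyloxy)phenyl]-5-hydroxy-4H-chromen-4-one | O=c1cc(-c2ccc(OCc3ccccc3)cc2)oc2cc(OCc3ccccc3)cc(O)c12 | intermediate
3 | 7-(benzyloxy)-2-[4-(benzyloxy)phenyl]-5-hydroxy-6-iodo-4H-chromen-4-one | O=c1cc(-c2ccc(OCc3ccccc3)cc2)oc2cc(OCc3ccccc3)c(I)c(O)c12 | intermediate
4 | 5,7-bis(benzyloxy)-2-[4-(benzyloxy)phenyl]-6-iodo-4H-chromen-4-one | O=c1cc(-c2ccc(OCc3ccccc3)cc2)oc2cc(OCc3ccccc3)c(I)c(OCc3ccccc3)c12 | intermediate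
5 | 3,4-dihydroxybenzaldehyde | O=Cc1ccc(O)c(O)c1 | starting material
6 | 2,2-diphenyl-1,3-benzodioxole-5-carbaldehyde | O=Cc1ccc2OC(c3ccccc3)(c3ccccc3)Oc2c1 | intermediate
7 | lithium α-amino alkoxide of 6 with LiN(Me)CH2CH2NMe2 (racemic at the hemiaminal carbon, not isolated) | CN(C)CCN(C)C(O[Li])c1ccc2OC(c3ccccc3)(c3ccccc3)Oc2c1 | intermediate
8 | C4-lithiated α-amino alkoxide (not isolated) | CN(C)CCN(C)C(O[Li])c1ccc2OC(c3ccccc3)(c3ccccc3)Oc2c1[Li] | intermediate
9 | lithium aryl(triisopropoxy)borate of the α-amino alkoxide (not isolated) | CN(C)CCN(C)C(O[Li])c1ccc2OC(c3ccccc3)(c3ccccc3)Oc2c1[B-](OC(C)C)(OC(C)C)OC(C)C.[Li+] | intermediate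
10 | (5-formyl-2,2-diphenyl-1,3-benzodioxol-4-yl)boronic acid | O=Cc1ccc2OC(c3ccccc3)(c3ccccc3)Oc2c1B(O)O | intermediate
11 | 4-{5,7-bis(benzyloxy)-2-[4-(benzyloxy)phenyl]-4-oxo-4H-chromen-6-yl}-2,2-diphenyl-1,3-benzodioxole-5-carbaldehyde (axis uncontrolled) | O=Cc1ccc2OC(c3ccccc3)(c3ccccc3)Oc2c1-c1c(OCc2ccccc2)cc2oc(-c3ccc(OCc4ccccc4)cc3)cc(=O)c2c1OCc1ccccc1 | intermediate
12 | 2,4,6-trihydroxyacetophenone | CC(=O)c1c(O)cc(O)cc1O | starting material
13 | 1-[2,4-bis(benzyloxy)-6-hydroxyphenyl]ethan-1-one | CC(=O)c1c(O)cc(OCc2ccccc2)cc1OCc1ccccc1 | intermediate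
14 | (2E)-1-[2,4-bis(benzyloxy)-6-hydroxyphenyl]-3-(4-{5,7-bis(benzyloxy)-2-[4-(benzyloxy)phenyl]-4-oxo-4H-chromen-6-yl}-2,2-diphenyl-1,3-benzodioxol-5-yl)prop-2-en-1-one | O=C(/C=C/c1ccc2OC(c3ccccc3)(c3ccccc3)Oc2c1-c1c(OCc2ccccc2)cc2oc(-c3ccc(OCc4ccccc4)cc3)cc(=O)c2c1OCc1ccccc1)c1c(O)cc(OCc2ccccc2)cc1OCc1ccccc1 | intermediate
15 | (2S)-5,7-bis(benzyloxy)-2-(4-{5,7-bis(benzyloxy)-2-[4-(benzyloxy)phenyl]-4-oxo-4H-chromen-6-yl}-2,2-diphenyl-1,3-benzodioxol-5-yl)-2,3-dihydro-4H-chromen-4-one | O=C1C[C@@H](c2ccc3OC(c4ccccc4)(c4ccccc4)Oc3c2-c2c(OCc3ccccc3)cc3oc(-c4ccc(OCc5ccccc5)cc4)cc(=O)c3c2OCc2ccccc2)Oc2cc(OCc3ccccc3)cc(OCc3ccccc3)c21 | intermediate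
16 | (2S)-2-{2-[5,7-dihydroxy-2-(4-hydroxyphenyl)-4-oxo-4H-chromen-6-yl]-3,4-dihydroxyphenyl}-5,7-dihydroxy-2,3-dihydro-4H-chromen-4-one (CNP0285181.1) | O=C1C[C@@H](c2ccc(O)c(O)c2-c2c(O)cc3oc(-c4ccc(O)cc4)cc(=O)c3c2O)Oc2cc(O)cc(O)c21 | target

**Step count and risks**

Total steps: 10. Longest linear sequence: 7 (steps 1, 2, 3, 6, 8, 9, 10).

Three steps most likely to fail:

Step 6 (tetra-ortho-substituted Suzuki–Miyaura coupling). The ortho-formyl, ortho-oxygenated boronic acid 10 can protodeboronate faster than it couples with the hindered iodide 4. Fallback: reverse the polarity of the two partners. It sets out from 6 and 4 and comes back at 11. Aldehyde 6 is lithiated exactly as in step 5 (through 7 and 8), and 8 is quenched at −78 °C with BrCCl2CCl2Br to give the lithium α-amino alkoxide of the bromo aldehyde F1 (not isolated). Aqueous HCl work-up releases 4-bromo-2,2-diphenyl-1,3-benzodioxole-5-carbaldehyde F2. Iodide 4 is converted by Miyaura borylation (B2pin2, PdCl2(dppf), KOAc, dioxane, 90 °C) into 5,7-bis(benzyloxy)-2-[4-(benzyloxy)phenyl]-6-(4,4,5,5-tetramethyl-1,3,2-dioxaborolan-2-yl)-4H-chromen-4-one F3. F2 and F3 are then coupled (Pd(OAc)2, SPhos, K3PO4, dioxane/H2O, 90 °C) to give 11. In this pairing oxidative addition takes place on the electron-poor ortho-formyl bromide and boron sits on the electron-rich ring, which transmetalates quickly.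

Step 8 (Claisen–Schmidt condensation). The aldehyde of 11 is flanked by the biaryl axis, and the tri-O-benzyl flavone can be opened by hydroxide over long reaction times. Fallback: a kinetic directed aldol followed by a separate dehydration. It sets out from 13 and 11 and comes back at 14. Ketone 13 is doubly deprotonated with LiN(SiMe3)2 (2.2 equiv, THF, −78 °C) to the dilithium enolate-phenoxide of 13 F4. F4 adds to 11 at −78 °C and, after aq. NH4Cl quench, gives the β-hydroxy ketone 1-[2,4-bis(benzyloxy)-6-hydroxyphenyl]-3-hydroxy-3-(4-{5,7-bis(benzyloxy)-2-[4-(benzyloxy)phenyl]-4-oxo-4H-chromen-6-yl}-2,2-diphenyl-1,3-benzodioxol-5-yl)propan-1-one F5. Mild dehydration (cat. TsOH·H2O, toluene, 40 °C) gives chalcone 14 without exposing the flavone to hydroxide.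

Step 9 (proposed new asymmetric oxa-Michael cyclization). The level and sense of induction on this hindered substrate are unproven. The two atropisomers of 14 may react at different rates, and turnover may be slow. A pilot run shows which of the two pseudo-enantiomeric squaramides delivers 2S. Fallback with known chemistry: racemic cyclization followed by chromatographic resolution. It sets out from 14 and comes back at 15. Chalcone 14 is cyclized with NaOAc in EtOH at reflux to racemic 5,7-bis(benzyloxy)-2-(4-{5,7-bis(benzyloxy)-2-[4-(benzyloxy)phenyl]-4-oxo-4H-chromen-6-yl}-2,2-diphenyl-1,3-benzodioxol-5-yl)-2,3-dihydro-4H-chromen-4-one F6. F6 is resolved by preparative SFC on an amylose tris(3,5-dimethylphenylcarbamate) phase to give 15. The (2R)-enantiomer F7 is recycled by base-mediated ring opening and re-closure (KOH, EtOH/THF, then NaOAc), which returns it to F6.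

**Further compounds**

F1 | step 6 | lithium α-amino alkoxide of 4-bromo-2,2-diphenyl-1,3-benzodioxole-5-carbaldehyde with LiN(Me)CH2CH2NMe2 (not isolated) | CN(C)CCN(C)C(O[Li])c1ccc2OC(c3ccccc3)(c3ccccc3)Oc2c1Br
F2 | step 6 | 4-bromo-2,2-diphenyl-1,3-benzodioxole-5-carbaldehyde | O=Cc1ccc2OC(c3ccccc3)(c3ccccc3)Oc2c1Br
F3 | step 6 | 5,7-bis(benzyloxy)-2-[4-(benzyloxy)phenyl]-6-(4,4,5,5-tetramethyl-1,3,2-dioxaborolan-2-yl)-4H-chromen-4-one | O=c1cc(-c2ccc(OCc3ccccc3)cc2)oc2cc(OCc3ccccc3)c(B3OC(C)(C)C(C)(C)O3)c(OCc3ccccc3)c12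
F4 | step 8 | dilithium enolate-phenoxide of 1-[2,4-bis(benzyloxy)-6-hydroxyphenyl]ethan-1-one (not isolated) | [Li]OC(=C)c1c(O[Li])cc(OCc2ccccc2)cc1OCc1ccccc1
F5 | step 8 | 1-[2,4-bis(benzyloxy)-6-hydroxyphenyl]-3-hydroxy-3-(4-{5,7-bis(benzyloxy)-2-[4-(benzyloxy)phenyl]-4-oxo-4H-chromen-6-yl}-2,2-diphenyl-1,3-benzodioxol-5-yl)propan-1-one (racemic carbinol) | O=C(CC(O)c1ccc2OC(c3ccccc3)(c3ccccc3)Oc2c1-c1c(OCc2ccccc2)cc2oc(-c3ccc(OCc4ccccc4)cc3)cc(=O)c2c1OCc1ccccc1)c1c(O)cc(OCc2ccccc2)cc1OCc1ccccc1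
F6 | step 9 | racemic 5,7-bis(benzyloxy)-2-(4-{5,7-bis(benzyloxy)-2-[4-(benzyloxy)phenyl]-4-oxo-4H-chromen-6-yl}-2,2-diphenyl-1,3-benzodioxol-5-yl)-2,3-dihydro-4H-chromen-4-one | O=C1CC(c2ccc3OC(c4ccccc4)(c4ccccc4)Oc3c2-c2c(OCc3ccccc3)cc3oc(-c4ccc(OCc5ccccc5)cc4)cc(=O)c3c2OCc2ccccc2)Oc2cc(OCc3ccccc3)cc(OCc3ccccc3)c21
F7 | step 9 | (2R)-5,7-bis(benzyloxy)-2-(4-{5,7-bis(benzyloxy)-2-[4-(benzyloxy)phenyl]-4-oxo-4H-chromen-6-yl}-2,2-diphenyl-1,3-benzodioxol-5-yl)-2,3-dihydro-4H-chromen-4-one | O=C1C[C@H](c2ccc3OC(c4ccccc4)(c4ccccc4)Oc3c2-c2c(OCc3ccccc3)cc3oc(-c4ccc(OCc5ccccc5)cc4)cc(=O)c3c2OCc2ccccc2)Oc2cc(OCc3ccccc3)cc(OCc3ccccc3)c21
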